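13 (8-(3,4-dimethoxyphenyl)-2,6-dimethoxy-1,4-naphthoquinone) ⇒ hydroquinone 12 by a two-electron oxidation.
12 ⇒ biaryl amide 5 + (E)-3-methoxyacrolein 6. The quinone ring is opened at C4–C4a and at C1–C2, and both bonds are made in one flask by a tandem directed metalation (anionic [3+3] annulation). CONEt2 becomes C1, and 6 delivers C4, C3 and C2 with the C2 methoxy group.
Enabling feature: C1 sits on C8a, whose ortho neighbours are C8 (blocked by the dimethoxyphenyl ring) and C4a (the only ortho C–H of 5), so a carboxamide at C1 can place lithium only on C4a. The C4–C3–C2(OMe) arc is a β-methoxyenal, electrophilic at C4, with a methoxy-acidified C–H at C2 that the E geometry holds cis to C4.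
5 ⇒ bromoamide 3 + boronic acid 4 (Suzuki–Miyaura coupling); 3 ⇒ commercial acid 1.
Ring order: both benzene rings are bought and joined in step 2. The quinone ring is the only ring built (step 3) and reaches the quinone level in step 4.

Key step: step 3

Assumption: (E)-3-methoxyprop-2-enal 6 is taken as a purchasable reagent (otherwise it comes from partial acid hydrolysis of 1,1,3,3-tetramethoxypropane). The target has no stereocentre, so only the E geometry of 6 matters.

Step 1
Reactants: 1 2-bromo-4-methoxybenzoic acid
Product: 3 2-bromo-N,N-diethyl-4-methoxybenzamide, via acid chloride 2 (not isolated)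
Conditions: (COCl)2, cat. DMF, CH2Cl2, 0 °C → rt, evaporate; Et2NH (3 equiv), CH2Cl2, 0 °C → rt
Reagents that add atoms: diethylamine, CCNCC; oxalyl chloride, O=C(Cl)C(=O)Cl (chlorine of 2 only)
Why: Acid chloride formation followed by Schotten–Baumann-type aminolysis is a standard amide synthesis and touches neither the aryl bromide nor the methyl ether.

Step 2
Reactants: 3 2-bromo-N,N-diethyl-4-methoxybenzamide, 4 (3,4-dimethoxyphenyl)boronic acid
Product: 5 2-(3,4-dimethoxyphenyl)-N,N-diethyl-4-methoxybenzamide
Conditions: Pd(PPh3)4 (5 mol %), K2CO3, DME/H2O, 85 °C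
Reagents that add atoms: none
Why: Suzuki–Miyaura coupling of ortho-bromobenzamides with arylboronic acids is a well-precedented biaryl synthesis in which the tertiary amide and the methyl ethers are inert.

Step 3
Reactants: 5 2-(3,4-dimethoxyphenyl)-N,N-diethyl-4-methoxybenzamide, 6 (E)-3-methoxyprop-2-enal
Product: 12 8-(3,4-dimethoxyphenyl)-2,6-dimethoxynaphthalene-1,4-diol, via aryllithium 7 (not isolated), via lithium alkoxide 8 (not isolated), via vinyllithium alkoxide 9 (not isolated), via oxidonaphthalenone 10 (not isolated), via dilithium diolate 11 (not isolated)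
Conditions: s-BuLi (1.1 equiv), TMEDA (3 equiv), THF, −78 °C; 6 (1.05 equiv), −78 °C; s-BuLi (1.5 equiv), −78 → 0 °C; degassed AcOH, −78 °C → rt, all under Ar
Reagents that add atoms: s-BuLi, CCC(C)[Li] (lithium of 7 to 11 only; none of its atoms stays in 12)
Why: Proposed new method: the tertiary amide steers s-BuLi to the only free ortho C–H of 5 (the future C4a) to give 7, which adds 1,2 to the aldehyde carbon of 6 and so makes the C4–C4a bond (8); a second portion of s-BuLi, held by the alkoxide and amide oxygens, then removes the enol-ether C–H that its own methoxy group acidifies and that the E geometry keeps cis to the carbinol carbon (9), this vinyllithium attacks the amide carbonyl and so makes the C1–C2 bond, LiNEt2 leaves (10) and then deprotonates C4–H, which aromatises the new ring to diolate 11, and acid gives 12. The closest known reaction types are the tandem directed metalation of benzamide/aryl aldehyde adducts that ends in anthraquinones, the anionic annulation of ortho-allylbenzamides to 1-naphthols and the α-lithiation of enol ethers; new is only that an enol-ether C–H replaces the aryl C–H in the second metalation. The one ring that closes, the six-membered future quinone ring, closes 6-exo-trig by addition–elimination at the amide carbonyl, which its two ortho neighbours twist out of the arene plane so that its π* lobe faces the incoming carbon. The carbinol carbon of 8, 9 and 10 forms as a racemate and becomes planar on aromatisation, so no stereocentre needs control. The step needs site selectivity in both metalations, 1,2-addition and one orientation of the three-carbon unit: the aryl group at C8 blocks the other ortho site, the amide outranks the methoxy groups as director, an alkyllithium at −78 °C (not a lithium amide at higher temperature) holds back remote metalation of the dimethoxyphenyl ring and fluorenone closure, the hard aryllithium prefers the carbonyl carbon of the vinylogous ester 6, and the polarity of 6 (aldehyde carbon to C4a, methoxy-bearing carbon to C1) leaves only the 2-methoxy isomer. If the second base takes the benzylic, allylic C4–H of 8 instead, the oxidoallyl anion can close through its methoxy-bearing end on the same amide and reaches the same 11, and a lithium placed on the ring C–H between the methoxy group and the carbinol arm cannot close and is simply reprotonated in the quench, so a modest excess of base covers both.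

Step 4
Reactants: 12 8-(3,4-dimethoxyphenyl)-2,6-dimethoxynaphthalene-1,4-diol
Product: 13 8-(3,4-dimethoxyphenyl)-2,6-dimethoxynaphthalene-1,4-dione
Conditions: Ag2O (2 equiv), anhydrous Na2SO4, CH2Cl2, rt, dark
Reagents that add atoms: none
Why: Oxidation of a 1,4-naphthohydroquinone with Ag2O is a standard mild quinone synthesis, and its neutral anhydrous medium spares the aryl methyl ethers and the vinylogous ester at C2.

Compound list
1 | 2-bromo-4-methoxybenzoic acid | COc1ccc(C(=O)O)c(Br)c1 | starting material
2 | 2-bromo-4-methoxybenzoyl chloride | COc1ccc(C(=O)Cl)c(Br)c1 | intermediate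
3 | 2-bromo-N,N-diethyl-4-methoxybenzamide | CCN(CC)C(=O)c1ccc(OC)cc1Br | intermediate
4 | (3,4-dimethoxyphenyl)boronic acid | COc1ccc(B(O)O)cc1OC | starting material
5 | 2-(3,4-dimethoxyphenyl)-N,N-diethyl-4-methoxybenzamide | CCN(CC)C(=O)c1ccc(OC)cc1-c1ccc(OC)c(OC)c1 | intermediate
6 | (E)-3-methoxyprop-2-enal | CO/C=C/C=O | starting material
7 | [2-(diethylcarbamoyl)-3-(3,4-dimethoxyphenyl)-5-methoxyphenyl]lithium | CCN(CC)C(=O)c1c([Li])cc(OC)cc1-c1ccc(OC)c(OC)c1 | intermediate
8 | lithium (E)-1-[2-(diethylcarbamoyl)-3-(3,4-dimethoxyphenyl)-5-methoxyphenyl]-3-methoxyprop-2-en-1-olate, racemic | CCN(CC)C(=O)c1c(C(O[Li])/C=C/OC)cc(OC)cc1-c1ccc(OC)c(OC)c1 | intermediate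
9 | 3-lithio derivative of 8 (lithium on the methoxy-bearing vinyl carbon, cis to the carbinol carbon), racemic | CCN(CC)C(=O)c1c(C(O[Li])/C=C(/OC)[Li])cc(OC)cc1-c1ccc(OC)c(OC)c1 | intermediate
10 | lithium salt of 8-(3,4-dimethoxyphenyl)-4-hydroxy-2,6-dimethoxynaphthalen-1(4H)-one, racemic | COC1=CC(O[Li])c2cc(OC)cc(-c3ccc(OC)c(OC)c3)c2C1=O | intermediate
11 | dilithium 8-(3,4-dimethoxyphenyl)-2,6-dimethoxynaphthalene-1,4-diolate | COc1cc(O[Li])c2cc(OC)cc(-c3ccc(OC)c(OC)c3)c2c1O[Li] | intermediate
12 | 8-(3,4-dimethoxyphenyl)-2,6-dimethoxynaphthalene-1,4-diol | COc1cc(O)c2cc(OC)cc(-c3ccc(OC)c(OC)c3)c2c1O | intermediate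
13 | 8-(3,4-dimethoxyphenyl)-2,6-dimethoxynaphthalene-1,4-dione | COC1=CC(=O)c2cc(OC)cc(-c3ccc(OC)c(OC)c3)c2C1=O | target

Total step count: 4. Longest linear sequence: 4 steps (1 → 3 → 5 → 12 → 13).

Steps most likely to fail

Step 3 (bears the label "Proposed new method:"). The second metalation may be misdirected. Remote metalation of the dimethoxyphenyl ring could be followed by closure on the amide, or the alkoxide could lactonise onto the amide before a carbanion forms. The fallback sets out from 5 and comes back to the route at 13. It makes the two bonds in separate flasks by known reaction types.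
- 5 is lithiated as before to 7 and transmetalated with CuBr·SMe2 to [2-(diethylcarbamoyl)-3-(3,4-dimethoxyphenyl)-5-methoxyphenyl]copper F1.
- In the presence of BF3·OEt2, F1 opens acrolein dimethyl acetal (3,3-dimethoxyprop-1-ene) in the SN2' sense. This should give 2-(3,4-dimethoxyphenyl)-N,N-diethyl-4-methoxy-6-[(E)-3-methoxyprop-2-enyl]benzamide F2.
- Isolated F2 has a far more acidic benzylic, allylic CH2. With LiN(i-Pr)2 (THF, −78 °C → rt) it should undergo the anionic annulation of ortho-allylbenzamides to 8-(3,4-dimethoxyphenyl)-2,6-dimethoxynaphthalen-1-ol F3.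
- Teuber oxidation of F3 with Fremy's salt, (KSO3)2NO (KH2PO4 buffer, acetone/H2O), at the free para position C4 should give 13.

Step 4. The electron-rich hydroquinone may autoxidise without control during isolation and handling, and the C2 methoxy group may be lost by hydrolysis of the vinylogous ester. The fallback sets out from crude 12 and comes back at 13.
- Crude 12 is acetylated at once (Ac2O, pyridine, Ar) to the bench-stable, chromatographable 8-(3,4-dimethoxyphenyl)-2,6-dimethoxynaphthalene-1,4-diyl diacetate F4.
- Purified F4 is methanolysed under air (K2CO3, MeOH, rt, short contact, then dilute acid). The liberated diolate is autoxidised directly to 13, and any methoxide exchange at C2 is degenerate.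

Step 2. Coupling next to the twisted amide may be sluggish while the electron-rich boronic acid protodeboronates. The fallback sets out from 3, reverses the polarity of the partners, and comes back at 5.
- Bromine–lithium exchange (n-BuLi, THF, −78 °C) gives [2-(diethylcarbamoyl)-5-methoxyphenyl]lithium F5.
- ZnCl2 turns F5 into [2-(diethylcarbamoyl)-5-methoxyphenyl]zinc chloride F6.
- Negishi coupling of F6 with commercial 4-iodo-1,2-dimethoxybenzene (Pd(PPh3)4, THF, 50 °C) should give 5.

Further compounds
F1 | step 3 | [2-(diethylcarbamoyl)-3-(3,4-dimethoxyphenyl)-5-methoxyphenyl]copper | CCN(CC)C(=O)c1c([Cu])cc(OC)cc1-c1ccc(OC)c(OC)c1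
F2 | step 3 | 2-(3,4-dimethoxyphenyl)-N,N-diethyl-4-methoxy-6-[(E)-3-methoxyprop-2-enyl]benzamide | CCN(CC)C(=O)c1c(C/C=C/OC)cc(OC)cc1-c1ccc(OC)c(OC)c1
F3 | step 3 | 8-(3,4-dimethoxyphenyl)-2,6-dimethoxynaphthalen-1-ol | COc1ccc2cc(OC)cc(-c3ccc(OC)c(OC)c3)c2c1O
F4 | step 4 | 8-(3,4-dimethoxyphenyl)-2,6-dimethoxynaphthalene-1,4-diyl diacetate | COc1cc(OC(C)=O)c2cc(OC)cc(-c3ccc(OC)c(OC)c3)c2c1OC(C)=O
F5 | step 2 | [2-(diethylcarbamoyl)-5-methoxyphenyl]lithium | CCN(CC)C(=O)c1ccc(OC)cc1[Li]
F6 | step 2 | [2-(diethylcarbamoyl)-5-methoxyphenyl]zinc chloride | CCN(CC)C(=O)c1ccc(OC)cc1[Zn]Cl
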